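**Retrosynthetic overview**
- The target is opened at the inter-unit ester: the dienoic acid of O-PMB-hymeglusin (lactone unit) acylates the 12-OH of a 12S,13S hydroxy diester (open unit). Neither C12–O bond is ever broken, and all four PMB groups fall in one final acidolysis.
- Both units come from one dienoate tail (C1–C10, 7R) and two mirror-image C11–C14 heads, joined at C10–C11 by a visible-light nickel/photoredox C(sp3)–C(sp3) coupling.
- The heads come from dimethyl (S)- and (R)-malate: Fráter–Seebach alkoxymethylation sets C13 anti to C12, then a hydroxyl-directed borane reduction frees the C11 carbinol.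
- The tail comes from (R)-citronellal: alkyne formation, ozonolysis, carboalumination/Negishi coupling, bromination.
- The only ring, the β-lactone, is closed after the C10–C11 coupling and before the ester union, by carboxyl activation with retention.

Assumption: the target is made exactly as the SMILES defines it (both C7 centres R; lactone unit 2R,3R; open unit 12S,13S), and ethyl (E)-3-iodobut-2-enoate, 4-methoxybenzyl chloromethyl ether and the benzoxazolium salt are purchased.

**Route**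

Step 1
Reactants: 1 (R)-citronellal
Product: 2 (4R)-4,8-dimethylnon-7-en-1-yne
Conditions: dimethyl (1-diazo-2-oxopropyl)phosphonate (1.3 equiv), K2CO3 (2 equiv), MeOH, 0 °C → rt
Reagents that add atoms: dimethyl (1-diazo-2-oxopropyl)phosphonate, CC(=O)C(=[N+]=[N-])P(=O)(OC)OC
Why: Seyferth–Gilbert homologation with the Ohira–Bestmann reagent turns the aldehyde into the terminal alkyne under mild carbonate conditions; the methyl-bearing stereocentre is β to the carbonyl, cannot enolise, and is carried unchanged.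

Step 2
Reactants: 2 (4R)-4,8-dimethylnon-7-en-1-yne
Product: 4 (4R)-4-methylhept-6-yn-1-ol, via (4R)-4-methylhept-6-ynal 3 (not isolated)
Conditions: O3, CH2Cl2/MeOH, −78 °C (Sudan Red 7B end point); then NaBH4, −78 °C → rt
Reagents that add atoms: ozone, [O-][O+]=O
Why: Chemoselective ozonolysis (the electron-rich trisubstituted alkene reacts far faster than the terminal alkyne) with reductive NaBH4 work-up gives the primary alcohol; no stereocentre is touched.

Step 3
Reactants: 4 (4R)-4-methylhept-6-yn-1-ol; 5 ethyl (2E)-3-iodobut-2-enoate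
Product: 7 ethyl (2E,4E,7R)-10-hydroxy-3,5,7-trimethyldeca-2,4-dienoate, via alkenylalane 6 (not isolated)
Conditions: AlMe3 (3 equiv), Cp2ZrCl2 (0.25 equiv), CH2Cl2, 0 °C → rt; volatiles removed; then 5, Pd(PPh3)4 (5 mol%), ZnCl2 (0.3 equiv), THF, rt; aq. potassium sodium tartrate
Reagents that add atoms: trimethylaluminium, C[Al](C)C
Why: Negishi zirconium-catalysed carboalumination adds methyl and aluminium syn with aluminium at the terminus to give the (E)-alkenylalane, and the palladium/zinc-catalysed Negishi cross-coupling with the (E)-iodoenoate retains both alkene geometries, so the 2E,4E-dienoate is set without any new stereocentre.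

Step 4
Reactants: 7 ethyl (2E,4E,7R)-10-hydroxy-3,5,7-trimethyldeca-2,4-dienoate
Product: 8 ethyl (2E,4E,7R)-10-bromo-3,5,7-trimethyldeca-2,4-dienoate
Conditions: CBr4 (1.2 equiv), PPh3 (1.25 equiv), CH2Cl2, 0 °C
Reagents that add atoms: carbon tetrabromide, BrC(Br)(Br)Br
Why: Appel bromination of the primary alcohol under neutral conditions leaves the dienoate and the remote stereocentre untouched.

Step 5
Reactants: 9 dimethyl (S)-malate; 10 4-methoxybenzyl chloromethyl ether
Product: 12 dimethyl (2S,3R)-2-hydroxy-3-[(4-methoxybenzyloxy)methyl]butanedioate, via dilithium dianion 11 (not isolated)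
Conditions: LiN(SiMe3)2 (2.2 equiv), THF, −78 → −20 °C; then 10 (1.1 equiv), −78 → −40 °C; aq. NH4Cl; chromatography
Reagents that add atoms: none
Why: Fráter–Seebach alkylation: the electrophile attacks the lithium-chelated alkoxide–enolate on the face opposite the C1 ester, setting C3 as R (2,3-anti, about 9:1 expected; the minor 2S,3S isomer is removed by chromatography) under control of the purchased C2 centre.

Step 6
Reactants: 12 dimethyl (2S,3R)-2-hydroxy-3-[(4-methoxybenzyloxy)methyl]butanedioate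
Product: 13 methyl (2R,3S)-3,4-dihydroxy-2-[(4-methoxybenzyloxy)methyl]butanoate
Conditions: BH3·SMe2 (1.05 equiv), NaBH4 (5 mol%), THF, 0 °C → rt; MeOH quench; used at once
Reagents that add atoms: none
Why: Hydroxyl-directed borane reduction (NaBH4-catalysed reduction of α-hydroxy esters) reduces only the ester next to the free hydroxyl; both stereocentres are unchanged and only the CIP labels move.

Step 7
Reactants: 14 dimethyl (R)-malate; 10 4-methoxybenzyl chloromethyl ether
Product: 16 dimethyl (2R,3S)-2-hydroxy-3-[(4-methoxybenzyloxy)methyl]butanedioate, via dilithium dianion 15 (not isolated)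
Conditions: LiN(SiMe3)2 (2.2 equiv), THF, −78 → −20 °C; then 10 (1.1 equiv), −78 → −40 °C; aq. NH4Cl; chromatography
Reagents that add atoms: none
Why: The same Fráter–Seebach alkylation in the mirror-image series sets C3 as S anti to the purchased 2R centre.

Step 8
Reactants: 16 dimethyl (2R,3S)-2-hydroxy-3-[(4-methoxybenzyloxy)methyl]butanedioate
Product: 17 methyl (2S,3R)-3,4-dihydroxy-2-[(4-methoxybenzyloxy)methyl]butanoate
Conditions: BH3·SMe2 (1.05 equiv), NaBH4 (5 mol%), THF, 0 °C → rt; MeOH quench; used at once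
Reagents that add atoms: none
Why: The same hydroxyl-directed borane reduction of the α-hydroxy ester; stereocentres unchanged.

Step 9
Reactants: 13 methyl (2R,3S)-3,4-dihydroxy-2-[(4-methoxybenzyloxy)methyl]butanoate; 8 ethyl (2E,4E,7R)-10-bromo-3,5,7-trimethyldeca-2,4-dienoate
Product: 19 1-ethyl 14-methyl (2E,4E,7R,12R,13R)-12-hydroxy-13-[(4-methoxybenzyloxy)methyl]-3,5,7-trimethyltetradeca-2,4-dienedioate, via benzoxazoline adduct 18 (not isolated)
Conditions: 5,7-di-tert-butyl-3-phenylbenzoxazolium tetrafluoroborate (1.0 equiv), pyridine (1.0 equiv), MTBE, rt, 30 min; then 8 (1.5 equiv), [Ir(ppy)2(dtbbpy)]PF6 (1.5 mol%), NiBr2·dme (7 mol%), 4,4′-di-tert-butyl-2,2′-bipyridine (8 mol%), K3PO4 (1.5 equiv), MTBE/DMA, degassed, 450 nm LEDs, 25 °C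
Reagents that add atoms: none
Why: Proposed new method: the bulky benzoxazolium salt should condense selectively with the unhindered primary hydroxyl of the unprotected vicinal diol to give 18; the excited iridium photocatalyst oxidises the anilinic nitrogen of 18, and loss of the C2 proton followed by β-scission (driven by formation of the benzoxazolone carbonyl) releases the primary β-hydroxyalkyl radical at C11; zerovalent nickel inserts into the primary C–Br bond of 8, the alkylnickel captures the radical, and the trivalent dialkylnickel reductively eliminates the C10–C11 bond while the reduced photocatalyst returns monovalent nickel to zerovalent nickel; C12 and C13 are never radical or metal-bound, so no stereocentre is formed or disturbed; the closest known reaction type is the nickel/photoredox deoxygenative cross-coupling of benzoxazolium-activated mono-alcohols with organic bromides, which has not been shown at the primary hydroxyl of a free 1,2-diol.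

Step 10
Reactants: 17 methyl (2S,3R)-3,4-dihydroxy-2-[(4-methoxybenzyloxy)methyl]butanoate; 8 ethyl (2E,4E,7R)-10-bromo-3,5,7-trimethyldeca-2,4-dienoate
Product: 21 1-ethyl 14-methyl (2E,4E,7R,12S,13S)-12-hydroxy-13-[(4-methoxybenzyloxy)methyl]-3,5,7-trimethyltetradeca-2,4-dienedioate, via benzoxazoline adduct 20 (not isolated)
Conditions: 5,7-di-tert-butyl-3-phenylbenzoxazolium tetrafluoroborate (1.0 equiv), pyridine (1.0 equiv), MTBE, rt, 30 min; then 8 (1.5 equiv), [Ir(ppy)2(dtbbpy)]PF6 (1.5 mol%), NiBr2·dme (7 mol%), 4,4′-di-tert-butyl-2,2′-bipyridine (8 mol%), K3PO4 (1.5 equiv), MTBE/DMA, degassed, 450 nm LEDs, 25 °C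
Reagents that add atoms: none
Why: Proposed new method: as in step 9, selective condensation at the primary hydroxyl of the mirror-image diol gives 20, photocatalytic oxidation and β-scission release the C11 β-hydroxyalkyl radical, and nickel (zerovalent insertion into the C–Br bond of 8, radical capture, reductive elimination from trivalent nickel) forges C10–C11 without touching C12 or C13; the closest known reaction type is the nickel/photoredox deoxygenative coupling of benzoxazolium-activated mono-alcohols with organic bromides.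

Step 11
Reactants: 19 1-ethyl 14-methyl (2E,4E,7R,12R,13R)-12-hydroxy-13-[(4-methoxybenzyloxy)methyl]-3,5,7-trimethyltetradeca-2,4-dienedioate
Product: 22 (2E,4E,7R,12R,13R)-12-hydroxy-13-[(4-methoxybenzyloxy)methyl]-3,5,7-trimethyltetradeca-2,4-dienedioic acid
Conditions: LiOH·H2O (8 equiv), THF/MeOH/H2O, 45 °C; then 1 M HCl to pH 3
Reagents that add atoms: lithium hydroxide, [Li+].[OH-]
Why: Saponification of both esters (the β-hydroxy ester hydrolyses faster than it enolises, and the carboxylate formed is not epimerisable), so C13 is kept.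

Step 12
Reactants: 22 (2E,4E,7R,12R,13R)-12-hydroxy-13-[(4-methoxybenzyloxy)methyl]-3,5,7-trimethyltetradeca-2,4-dienedioic acid
Product: 24 (2E,4E,7R)-11-[(2R,3R)-3-[(4-methoxybenzyloxy)methyl]-4-oxooxetan-2-yl]-3,5,7-trimethylundeca-2,4-dienoic acid, via sulfonic mixed anhydride 23 (not isolated)
Conditions: PhSO2Cl (3 equiv), pyridine (0.02 M), 0 → 4 °C, 16 h; then aq. NaHCO3/THF, 0 °C, 30 min; citric acid to pH 4
Reagents that add atoms: none
Why: β-Lactonisation by carboxyl activation (Adam's benzenesulfonyl chloride/pyridine method): the 12-hydroxyl attacks the activated C14 carbonyl, so the C12–O bond is not broken and the anti hydroxy acid closes with retention to the trans (2R,3R) lactone; the transiently activated dienoic acid has no internal nucleophile and is returned by the bicarbonate wash.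

Step 13
Reactants: 21 1-ethyl 14-methyl (2E,4E,7R,12S,13S)-12-hydroxy-13-[(4-methoxybenzyloxy)methyl]-3,5,7-trimethyltetradeca-2,4-dienedioate
Product: 25 (2E,4E,7R,12S,13S)-12-hydroxy-13-[(4-methoxybenzyloxy)methyl]-3,5,7-trimethyltetradeca-2,4-dienedioic acid
Conditions: LiOH·H2O (8 equiv), THF/MeOH/H2O, 45 °C; then 1 M HCl to pH 3
Reagents that add atoms: lithium hydroxide, [Li+].[OH-]
Why: Saponification of both esters as in step 11, without epimerisation at C13.

Step 14
Reactants: 25 (2E,4E,7R,12S,13S)-12-hydroxy-13-[(4-methoxybenzyloxy)methyl]-3,5,7-trimethyltetradeca-2,4-dienedioic acid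
Product: 26 bis(4-methoxybenzyl) (2E,4E,7R,12S,13S)-12-hydroxy-13-[(4-methoxybenzyloxy)methyl]-3,5,7-trimethyltetradeca-2,4-dienedioate
Conditions: 4-methoxybenzyl chloride (2.3 equiv), Cs2CO3 (1.1 equiv), Bu4NI (10 mol%), DMF, rt
Reagents that add atoms: 4-methoxybenzyl chloride, COc1ccc(CCl)cc1
Why: Carboxylate O-alkylation (SN2) esterifies both acids while the hindered secondary hydroxyl is not alkylated under carbonate conditions; no stereocentre is involved.

Step 15
Reactants: 26 bis(4-methoxybenzyl) (2E,4E,7R,12S,13S)-12-hydroxy-13-[(4-methoxybenzyloxy)methyl]-3,5,7-trimethyltetradeca-2,4-dienedioate; 24 (2E,4E,7R)-11-[(2R,3R)-3-[(4-methoxybenzyloxy)methyl]-4-oxooxetan-2-yl]-3,5,7-trimethylundeca-2,4-dienoic acid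
Product: 28 tetra-PMB-protected target, via Yamaguchi mixed anhydride 27 (not isolated)
Conditions: 24 (1.3 equiv), 2,4,6-trichlorobenzoyl chloride (1.3 equiv), Et3N (1.5 equiv), toluene, rt, 1 h; then 26, DMAP (1.0 equiv), toluene, rt
Reagents that add atoms: none
Why: Yamaguchi esterification acylates the only free hydroxyl (12-OH of 26) with the dienoic acid of 24; the C12–O bond is not broken, so 12S is retained, and β-lactones are known to survive DMAP-mediated esterification at room temperature.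

Step 16
Reactants: 28 tetra-PMB-protected target
Product: 29 target
Conditions: TFA/CH2Cl2 (1:4), anisole (20 equiv), 0 °C → rt, 1.5 h; evaporate; MeOH/H2O, rt; reverse-phase HPLC
Reagents that add atoms: none
Why: Acidolysis of the two PMB esters and two PMB ethers with anisole as cation scavenger; the β-lactone, the secondary dienoate ester and the dienoic acids tolerate dilute TFA, and no stereocentre is touched.

**Compound list**

1 | (R)-citronellal [(3R)-3,7-dimethyloct-6-enal] | O=CC[C@H](C)CCC=C(C)C | starting material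
2 | (4R)-4,8-dimethylnon-7-en-1-yne | C#CC[C@H](C)CCC=C(C)C | intermediate
3 | (4R)-4-methylhept-6-ynal | C#CC[C@H](C)CCC=O | intermediate
4 | (4R)-4-methylhept-6-yn-1-ol | C#CC[C@H](C)CCCO | intermediate
5 | ethyl (2E)-3-iodobut-2-enoate | CCOC(=O)/C=C(C)/I | starting material
6 | dimethyl[(1E,4R)-7-(dimethylalumanyloxy)-2,4-dimethylhept-1-en-1-yl]alumane | C[Al](C)/C=C(\C)C[C@H](C)CCCO[Al](C)C | intermediate
7 | ethyl (2E,4E,7R)-10-hydroxy-3,5,7-trimethyldeca-2,4-dienoate | CCOC(=O)/C=C(C)/C=C(\C)C[C@H](C)CCCO | intermediate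
8 | ethyl (2E,4E,7R)-10-bromo-3,5,7-trimethyldeca-2,4-dienoate | CCOC(=O)/C=C(C)/C=C(\C)C[C@H](C)CCCBr | intermediate
9 | dimethyl (S)-malate | COC(=O)C[C@H](O)C(=O)OC | starting material
10 | 4-methoxybenzyl chloromethyl ether [1-(chloromethoxymethyl)-4-methoxybenzene] | COc1ccc(COCCl)cc1 | starting material
11 | dilithium alkoxide–enolate dianion of dimethyl (S)-malate | [Li+].[Li+].COC(=O)[C@@H]([O-])C=C([O-])OC | intermediate
12 | dimethyl (2S,3R)-2-hydroxy-3-[(4-methoxybenzyloxy)methyl]butanedioate | COC(=O)[C@@H](O)[C@@H](COCc1ccc(OC)cc1)C(=O)OC | intermediate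
13 | methyl (2R,3S)-3,4-dihydroxy-2-[(4-methoxybenzyloxy)methyl]butanoate | OC[C@@H](O)[C@@H](COCc1ccc(OC)cc1)C(=O)OC | intermediate
14 | dimethyl (R)-malate | COC(=O)C[C@@H](O)C(=O)OC | starting material
15 | dilithium alkoxide–enolate dianion of dimethyl (R)-malate | [Li+].[Li+].COC(=O)[C@H]([O-])C=C([O-])OC | intermediate
16 | dimethyl (2R,3S)-2-hydroxy-3-[(4-methoxybenzyloxy)methyl]butanedioate | COC(=O)[C@H](O)[C@H](COCc1ccc(OC)cc1)C(=O)OC | intermediate
17 | methyl (2S,3R)-3,4-dihydroxy-2-[(4-methoxybenzyloxy)methyl]butanoate | OC[C@H](O)[C@H](COCc1ccc(OC)cc1)C(=O)OC | intermediate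
18 | methyl (2R,3S)-4-[(5,7-di-tert-butyl-3-phenyl-2,3-dihydro-1,3-benzoxazol-2-yl)oxy]-3-hydroxy-2-[(4-methoxybenzyloxy)methyl]butanoate | CC(C)(C)c1cc(C(C)(C)C)c2OC(OC[C@@H](O)[C@@H](COCc3ccc(OC)cc3)C(=O)OC)N(c3ccccc3)c2c1 | intermediate
19 | 1-ethyl 14-methyl (2E,4E,7R,12R,13R)-12-hydroxy-13-[(4-methoxybenzyloxy)methyl]-3,5,7-trimethyltetradeca-2,4-dienedioate | CCOC(=O)/C=C(C)/C=C(\C)C[C@H](C)CCCC[C@@H](O)[C@@H](COCc1ccc(OC)cc1)C(=O)OC | intermediate
20 | methyl (2S,3R)-4-[(5,7-di-tert-butyl-3-phenyl-2,3-dihydro-1,3-benzoxazol-2-yl)oxy]-3-hydroxy-2-[(4-methoxybenzyloxy)methyl]butanoate | CC(C)(C)c1cc(C(C)(C)C)c2OC(OC[C@H](O)[C@H](COCc3ccc(OC)cc3)C(=O)OC)N(c3ccccc3)c2c1 | intermediate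
21 | 1-ethyl 14-methyl (2E,4E,7R,12S,13S)-12-hydroxy-13-[(4-methoxybenzyloxy)methyl]-3,5,7-trimethyltetradeca-2,4-dienedioate | CCOC(=O)/C=C(C)/C=C(\C)C[C@H](C)CCCC[C@H](O)[C@H](COCc1ccc(OC)cc1)C(=O)OC | intermediate
22 | (2E,4E,7R,12R,13R)-12-hydroxy-13-[(4-methoxybenzyloxy)methyl]-3,5,7-trimethyltetradeca-2,4-dienedioic acid | OC(=O)/C=C(C)/C=C(\C)C[C@H](C)CCCC[C@@H](O)[C@@H](COCc1ccc(OC)cc1)C(=O)O | intermediate
23 | C14 benzenesulfonic mixed anhydride of 22 | OC(=O)/C=C(C)/C=C(\C)C[C@H](C)CCCC[C@@H](O)[C@@H](COCc1ccc(OC)cc1)C(=O)OS(=O)(=O)c1ccccc1 | intermediate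
24 | (2E,4E,7R)-11-[(2R,3R)-3-[(4-methoxybenzyloxy)methyl]-4-oxooxetan-2-yl]-3,5,7-trimethylundeca-2,4-dienoic acid (O-PMB-hymeglusin) | OC(=O)/C=C(C)/C=C(\C)C[C@H](C)CCCC[C@H]1OC(=O)[C@@H]1COCc1ccc(OC)cc1 | intermediate
25 | (2E,4E,7R,12S,13S)-12-hydroxy-13-[(4-methoxybenzyloxy)methyl]-3,5,7-trimethyltetradeca-2,4-dienedioic acid | OC(=O)/C=C(C)/C=C(\C)C[C@H](C)CCCC[C@H](O)[C@H](COCc1ccc(OC)cc1)C(=O)O | intermediate
26 | bis(4-methoxybenzyl) (2E,4E,7R,12S,13S)-12-hydroxy-13-[(4-methoxybenzyloxy)methyl]-3,5,7-trimethyltetradeca-2,4-dienedioate | COc1ccc(COC(=O)/C=C(C)/C=C(\C)C[C@H](C)CCCC[C@H](O)[C@H](COCc2ccc(OC)cc2)C(=O)OCc2ccc(OC)cc2)cc1 | intermediate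
27 | 2,4,6-trichlorobenzoic mixed anhydride of 24 | Clc1cc(Cl)c(C(=O)OC(=O)/C=C(C)/C=C(\C)C[C@H](C)CCCC[C@H]2OC(=O)[C@@H]2COCc2ccc(OC)cc2)c(Cl)c1 | intermediate
28 | bis(4-methoxybenzyl) (2E,4E,7R,12S,13S)-13-[(4-methoxybenzyloxy)methyl]-3,5,7-trimethyl-12-{[(2E,4E,7R)-11-[(2R,3R)-3-[(4-methoxybenzyloxy)methyl]-4-oxooxetan-2-yl]-3,5,7-trimethylundeca-2,4-dienoyl]oxy}tetradeca-2,4-dienedioate | COc1ccc(COC(=O)/C=C(C)/C=C(\C)C[C@H](C)CCCC[C@H](OC(=O)/C=C(C)/C=C(\C)C[C@H](C)CCCC[C@H]2OC(=O)[C@@H]2COCc2ccc(OC)cc2)[C@H](COCc2ccc(OC)cc2)C(=O)OCc2ccc(OC)cc2)cc1 | intermediate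
29 | target | CC(=C\C(=O)O)/C=C(\C)C[C@H](C)CCCC[C@H](OC(=O)/C=C(C)/C=C(\C)C[C@H](C)CCCC[C@H]1OC(=O)[C@@H]1CO)[C@H](CO)C(=O)O | target

**Step count and risks**

Total steps: 16. Longest linear sequence: 9 steps (1 → 2 → 4 → 7 → 8 → 19 → 22 → 24 → 28 → 29).

Steps most likely to fail:

Step 9 (proposed new coupling). Possible problems:
- incomplete primary-over-secondary selectivity of the benzoxazolium condensation, or exchange of the adduct onto the neighbouring hydroxyl;
- lactonisation of diol 13 before activation;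
- 1,6-hydrogen transfer from the PMB methylene to the C11 radical;
- 6-exo cyclisation of the C10 radical from 8 onto C5, or sensitised E/Z scrambling of the dienoate (the low-triplet-energy iridium complex is chosen to avoid this; [Ru(bpy)3](PF6)2 is the substitute if scrambling is seen).

Fallback with known chemistry, setting out from 13 and 8 and returning at 19: selective Appel iodination of the primary hydroxyl of 13 (I2, PPh3, imidazole, 0 °C) gives methyl (2R,3S)-3-hydroxy-4-iodo-2-[(4-methoxybenzyloxy)methyl]butanoate F1. Silylation (Et3SiCl, imidazole) gives methyl (2R,3S)-4-iodo-2-[(4-methoxybenzyloxy)methyl]-3-(triethylsilyloxy)butanoate F2. Zinc insertion into 8 (Zn dust, LiCl, THF, 50 °C) gives bromo[(4R,6E,8E)-10-ethoxy-4,6,8-trimethyl-10-oxodeca-6,8-dien-1-yl]zinc F3. A nickel-catalysed alkyl–alkyl Negishi coupling of F2 with F3 (Ni(cod)2, 2,2′:6′,2″-terpyridine, THF/DMA, rt) gives 1-ethyl 14-methyl (2E,4E,7R,12R,13R)-13-[(4-methoxybenzyloxy)methyl]-3,5,7-trimethyl-12-(triethylsilyloxy)tetradeca-2,4-dienedioate F4, and HF·pyridine removes the silyl group to give 19.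

Step 10 (the same proposed coupling on the mirror-image head; same failure modes). Fallback with known chemistry, setting out from 17 and 8 and returning at 21: the same iodination gives methyl (2S,3R)-3-hydroxy-4-iodo-2-[(4-methoxybenzyloxy)methyl]butanoate F5, and silylation gives methyl (2S,3R)-4-iodo-2-[(4-methoxybenzyloxy)methyl]-3-(triethylsilyloxy)butanoate F6. The nickel/terpyridine Negishi coupling of F6 with the zinc reagent bromo[(4R,6E,8E)-10-ethoxy-4,6,8-trimethyl-10-oxodeca-6,8-dien-1-yl]zinc F3 gives 1-ethyl 14-methyl (2E,4E,7R,12S,13S)-13-[(4-methoxybenzyloxy)methyl]-3,5,7-trimethyl-12-(triethylsilyloxy)tetradeca-2,4-dienedioate F7, and HF·pyridine gives 21.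

Step 12 (β-lactonisation of a hydroxy diacid). The dienoic acid is activated alongside the C14 acid and may acylate the 12-hydroxyl of a second molecule before the four-membered ring closes. The fallback removes the free dienoic acid from this step; it sets out from 7 and returns at 24:
- titanate transesterification (Ti(OiPr)4 cat., allyl alcohol, 80 °C) gives prop-2-en-1-yl (2E,4E,7R)-10-hydroxy-3,5,7-trimethyldeca-2,4-dienoate F8;
- Appel bromination gives prop-2-en-1-yl (2E,4E,7R)-10-bromo-3,5,7-trimethyldeca-2,4-dienoate F9;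
- coupling with 13 as in step 9 gives 14-methyl 1-prop-2-en-1-yl (2E,4E,7R,12R,13R)-12-hydroxy-13-[(4-methoxybenzyloxy)methyl]-3,5,7-trimethyltetradeca-2,4-dienedioate F10;
- LiOH (1.1 equiv, 0 °C) cleaves only the saturated methyl ester and spares the cross-conjugated allyl ester, giving (2E,4E,7R,12R,13R)-12-hydroxy-13-[(4-methoxybenzyloxy)methyl]-3,5,7-trimethyltetradeca-2,4-dienedioic acid 1-(prop-2-en-1-yl) ester F11;
- PhSO2Cl/pyridine now lactonises a mono-acid cleanly to prop-2-en-1-yl (2E,4E,7R)-11-[(2R,3R)-3-[(4-methoxybenzyloxy)methyl]-4-oxooxetan-2-yl]-3,5,7-trimethylundeca-2,4-dienoate F12;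
- Pd(PPh3)4 with morpholine removes the allyl group under neutral conditions to give 24.

Further compounds

F1 | step 9 | methyl (2R,3S)-3-hydroxy-4-iodo-2-[(4-methoxybenzyloxy)methyl]butanoate | IC[C@@H](O)[C@@H](COCc1ccc(OC)cc1)C(=O)OC
F2 | step 9 | methyl (2R,3S)-4-iodo-2-[(4-methoxybenzyloxy)methyl]-3-(triethylsilyloxy)butanoate | IC[C@@H](O[Si](CC)(CC)CC)[C@@H](COCc1ccc(OC)cc1)C(=O)OC
F3 | step 9 | bromo[(4R,6E,8E)-10-ethoxy-4,6,8-trimethyl-10-oxodeca-6,8-dien-1-yl]zinc | CCOC(=O)/C=C(C)/C=C(\C)C[C@H](C)CCC[Zn]Br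
F4 | step 9 | 1-ethyl 14-methyl (2E,4E,7R,12R,13R)-13-[(4-methoxybenzyloxy)methyl]-3,5,7-trimethyl-12-(triethylsilyloxy)tetradeca-2,4-dienedioate | CCOC(=O)/C=C(C)/C=C(\C)C[C@H](C)CCCC[C@@H](O[Si](CC)(CC)CC)[C@@H](COCc1ccc(OC)cc1)C(=O)OC
F5 | step 10 | methyl (2S,3R)-3-hydroxy-4-iodo-2-[(4-methoxybenzyloxy)methyl]butanoate | IC[C@H](O)[C@H](COCc1ccc(OC)cc1)C(=O)OC
F6 | step 10 | methyl (2S,3R)-4-iodo-2-[(4-methoxybenzyloxy)methyl]-3-(triethylsilyloxy)butanoate | IC[C@H](O[Si](CC)(CC)CC)[C@H](COCc1ccc(OC)cc1)C(=O)OC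
F7 | step 10 | 1-ethyl 14-methyl (2E,4E,7R,12S,13S)-13-[(4-methoxybenzyloxy)methyl]-3,5,7-trimethyl-12-(triethylsilyloxy)tetradeca-2,4-dienedioate | CCOC(=O)/C=C(C)/C=C(\C)C[C@H](C)CCCC[C@H](O[Si](CC)(CC)CC)[C@H](COCc1ccc(OC)cc1)C(=O)OC
F8 | step 12 | prop-2-en-1-yl (2E,4E,7R)-10-hydroxy-3,5,7-trimethyldeca-2,4-dienoate | C=CCOC(=O)/C=C(C)/C=C(\C)C[C@H](C)CCCO
F9 | step 12 | prop-2-en-1-yl (2E,4E,7R)-10-bromo-3,5,7-trimethyldeca-2,4-dienoate | C=CCOC(=O)/C=C(C)/C=C(\C)C[C@H](C)CCCBr
F10 | step 12 | 14-methyl 1-prop-2-en-1-yl (2E,4E,7R,12R,13R)-12-hydroxy-13-[(4-methoxybenzyloxy)methyl]-3,5,7-trimethyltetradeca-2,4-dienedioate | C=CCOC(=O)/C=C(C)/C=C(\C)C[C@H](C)CCCC[C@@H](O)[C@@H](COCc1ccc(OC)cc1)C(=O)OC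
F11 | step 12 | (2E,4E,7R,12R,13R)-12-hydroxy-13-[(4-methoxybenzyloxy)methyl]-3,5,7-trimethyltetradeca-2,4-dienedioic acid 1-(prop-2-en-1-yl) ester | C=CCOC(=O)/C=C(C)/C=C(\C)C[C@H](C)CCCC[C@@H](O)[C@@H](COCc1ccc(OC)cc1)C(=O)O
F12 | step 12 | prop-2-en-1-yl (2E,4E,7R)-11-[(2R,3R)-3-[(4-methoxybenzyloxy)methyl]-4-oxooxetan-2-yl]-3,5,7-trimethylundeca-2,4-dienoate | C=CCOC(=O)/C=C(C)/C=C(\C)C[C@H](C)CCCC[C@H]1OC(=O)[C@@H]1COCc1ccc(OC)cc1
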